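The readings stem from a simulated flask from invented constants; the scatter is artificial.

After 80.0 min a leftover of 72.3 % of the substrate G charged to the birch flask has not reached the product E, so E has room to grow in that flask. In these flasks G gives the intermediate L on the catalyst D, which forms from the charged J. L then takes up X, dissolved from the held gas Z, and gives E.

| flask | G | Z | J | remark | time |
|---|---|---|---|---|---|
| cedar | 0.035 M | 24 mM (held) | 1.5 mol% | run made earlier |  |
| birch | 0.13 M | 24 mM (held) | 1.5 mol% | run made earlier |  |
| south-west | 0.050 M | 24 mM (held) | 1.5 mol% |  | 2.5 h |
| north-east | 0.10 M | 24 mM (held) | 1.5 mol% |  | 2.5 h |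
| south-east | 0.20 M | 24 mM (held) | 1.5 mol% |  | 2.5 h |

| run | time / min | E / % |
|---|---|---|
| cedar | 10.0 | 0 |
| cedar | 20.0 | 0 |
| cedar | 30.0 | 3.3 |
| cedar | 40.0 | 5.7 |
| cedar | 50.0 | 10.0 |
| cedar | 60.0 | 14.4 |
| cedar | 80.0 | 25.1 |
| birch | 10.0 | 0 |
| birch | 20.0 | 4.3 |
| birch | 30.0 | 8.1 |
| birch | 40.0 | 13.1 |
| birch | 50.0 | 15.4 |
| birch | 60.0 | 20.1 |
| birch | 80.0 | 27.7 |

(readings scatter by 1 percentage point)

- [E] at the end for south-west, north-east, south-east, in this order
- how that number moves from the first to the last of them (rises, then falls / falls all the way / hardly changes / rises all the way / falls, then rises)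

- at the start none of X is dissolved
- the numbers in the tables scatter by 1 percentage point (one standard deviation)
- reactions considered so far: G + D -> D + L; Z <-> X; X + D + L -> D + E; J -> D
- "hardly changes" means that all values lie within two and a half points (for a concentration: within two and a half percent of the largest)

A bench rule says that, at the same loading of J and the same held Z, the percent of E at a given time does not depend on the charge of G. At 80.0 min cedar reads 25.1 % and birch 27.7 %, a gap of 2.6 percentage points against a scatter of 1 point per reading. At this one time the rule looks usable. Over its last stretch cedar gains a fraction 0.00535 /min of its charge, as a reading. Carried on to 2.5 h, that gives 62.5 %. The rule then gives 0.0313 M, 0.0625 M and 0.125 M.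

The rule asks for more E per minute as the charge grows, but X has to cross over from Z. From 30.0 min to 80.0 min birch makes E at 0.510 mM/min. This reading is taken here as the supply ceiling, the most E per minute that the crossing of Z to X feeds, a rate-limiting step. Per unit of charge, birch gains 0.00392 /min, less than cedar's fraction, so on these scattered readings, taken over different stretches, birch has left the rule. The ratio of ceiling to fraction gives a crossing charge of 0.0953 M, as a reading. South-west stands at 0.525 of it, north-east at 1.05, south-east at 2.10.

South-east stands beyond the crossing, so it goes by the ceiling, which over 2.5 h, with no lag subtracted, gives 0.0764 M, less than the rule's figure. For north-east, close to the crossing, this reckoning takes the smaller figure, the rule's 0.0625 M, less than that total. This reckoning commits to 0.0313 M, 0.0625 M and 0.0764 M, a row that rises all the way.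

The forecast, which differs from this reckoning, gave 0.028 M, 0.051 M and 0.08 M, rises all the way, on the grounds of “saturation or a gas-supply limit”.

The flask gives 0.0308 M, 0.0588 M and 0.0765 M: rises all the way.

    G + D → D + L (k = 1.57 /M/s)
    Z ⇌ X, rate k2*(csat - [X]) (kL = 3.85 × 10⁻⁴ /s)
    X + D + L → D + E (k = 14.5 /M²/s)
    J → D (k = 0.00129 /s)

In south-east at 2.50 h, E stands at 1.00 of the ceiling's total, while X is down at 0.00159 M, far below the saturation value 24 mM, and 61.8 % of the charge still waits as L. In south-west, E reaches 0.403 of that same total, X stands higher at 0.0143 M, and at 2.50 h X is made 1.25 times faster than it is used up.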